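The time of reading was 6.0 min, and I began with it, since the question is what two new flasks hold at that moment.

| flask | free monomer | protic impurity | initiator | remark | time |
|---|---|---|---|---|---|
| Sunday's | 0.10 M (fed, over 2.0 min) | 2 mM | 0.060 mM | run made earlier |  |
| Friday's | 0.10 M (fed, over 2.0 min) | 2 mM | 0.16 mM | run made earlier |  |
| Wednesday's | 0.10 M (fed, over 2.0 min) | 2 mM | 0.24 mM | run made earlier |  |
| south-east | 0.10 M (fed, over 2.0 min) | 2.00 mM | 0.32 mM |  | 6.0 min |
| north-east | 0.10 M (fed, over 2.0 min) | 2.00 mM | 0.080 mM |  | 6.0 min |

- Sunday's (time / min: monomer in chains / %, free monomer / %): 0.250: 3.0, 7.7; 0.417: 4.7, 14.2; 0.833: 9.7, 32.3; 1.50: 9.5, 64.7; 3.00: 10.6, 89.4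
- Friday's (time / min: monomer in chains / %, free monomer / %): 0.667: 8.9, 23.3; 1.33: 13.7, 52.3; 2.00: 13.0, 83.3; 2.50: 14.5, 82.9; 3.00: 14.6, 81.6
- Wednesday's (time / min: monomer in chains / %, free monomer / %): 0.250: 3.5, 6.6; 0.833: 11.8, 25.3; 1.33: 15.8, 50.9; 2.00: 16.3, 82.4; 3.00: 17.8, 79.9

(each reading ± 1 percentage point)

- the average divides the monomer in chains by the number of chains, living and dead together; two radicals that join make one chain
- the analysis behind the earlier runs scatters by 1 percentage point, standard deviation
- the earlier runs do not show the number of chains; that part of a forecast is a guess
- percentages count the whole charge, also what has not yet gone in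

- which of the two ends with the longer chains by the average number of monomer units in a chain (living and dead chains, two that joined counted as one) ("neither" if they lie within 10%) (south-east / north-east / neither)
- average number of monomer units in a chain (living and dead chains, two that joined counted as one) at the end, south-east
- average number of monomer units in a chain (living and dead chains, two that joined counted as one) at the end, north-east

Turning the time by hand, I expected little. Wednesday's monomer in chains moved 1.5 percentage points between 2.00 min and 3.00 min, against a scatter of 1 point, so I took the 3.00 min readings as ends.

Turning the initiator, I went to logarithms. Between Sunday's 10.6% and Wednesday's 17.8%, the log of the ratio in monomer in chains over the log of the ratio in c(initiator) gave an apparent order of 0.374. That line puts Friday's run, which I had not used, at 15.3%; it read 14.6%.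

The protic impurity could stop radicals or consume monomer. The two columns at 3.00 min fall short of the charge by 2.03% on average over the runs, and c(protic impurity) is 2.00% of the charge. So I booked it against free monomer and guessed that radicals end by joining: two radicals per initiator, two per chain, one chain per initiator. The earlier runs do not show the number of chains, so this stayed a guess. Length is then monomer in chains over c(initiator), and at the monomer charge, feed and impurity of these runs it falls as c(initiator) to the power 0.626, the length exponent.

From the nearest runs I reckoned 19.8% in chains for south-east and 11.8% for north-east. That makes about 61.9 and 148 units.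

The forecast also chose north-east, but with 100 units for south-east and 200 for north-east, suggesting that “radicals are lost by coupling early and by the impurity”. My two figures stood lower than its two.

The longer chains came in north-east: 55.4 units in south-east and 136 in north-east.

    2 growing radical → dead chain (k = 1.10 × 10⁹ M⁻¹ s⁻¹)
    free monomer + initiating radical → growing radical + monomer in chains (k = 7.15 × 10⁶ M⁻¹ s⁻¹)
    protic impurity + free monomer → quenched substrate (k = 16.5 M⁻¹ s⁻¹)
    free monomer + growing radical → monomer in chains + growing radical, rate k4*[growing radical]*[free monomer] (k = 7.94 × 10⁵ M⁻¹ s⁻¹)
    initiator → 2 initiating radical (k = 0.131 s⁻¹)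
    free monomer → decomposition product (k = 2.91 × 10⁻⁵ s⁻¹)

In south-east, dead chain stood at 3.20 × 10⁻⁴ M at 6.00 min, the same figure as the initiator charge of 0.32 mM. The length exponent, applied to south-east's 55.4 with the ratio of the two charges, gives 132 for north-east, which ended at 136.

A neighbour of north-east was charged with 2.0 × 10⁻⁴ M of initiator. From north-east's 136, the length exponent gives 76.9 units there, and the computed flask gives 76.1.

The numbers in the tables stem from a simulated flask with constants of no real substance.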